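## Retrosynthetic overview

1. Lignan numbering is used: oxolane O1/C2/C3/C4/C5 = O/C7/C8/C8'/C9'. Agastinol ⇒ acylation of C9–O and loss of three O-benzyl groups ⇒ (7R,8S,8'S)-di-O-benzyllariciresinol + 4-(benzyloxy)benzoic acid.
2. Oxolane ⇒ cut C8–C8' (ring C3–C4) to an acyclic epoxy cinnamyl ether. Ti(III) opens the terminal C8/C9 oxirane to a C8 radical that closes 5-exo on C8'=C7'. This radical β,β'-union of two like-polarised C6C3 units makes the ring, the C–C bond, C8, C8' and the free C9–OH in one operation, all relayed from C7.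
3. Enabling feature: ring atom C3 (C8) bears the exocyclic C9–O bond, the retron of a reductively opened oxirane. Its neighbour C4 (C8') bears the exocyclic benzylic C7'H2, the retron of a styrene radical acceptor. O1–C5 (C9') is an allyl ether link attached to the benzylic stereocentre C2 (C7).
4. Epoxy ether ⇒ Williamson union of a (1S,2R)-epoxy alcohol (C7 set by Sharpless kinetic resolution) with a cinnamyl bromide. Both halves come from O-benzylvanillin.
5. Ring order: the three arenes are bought. The oxirane (temporary, step 2) is consumed when the oxolane, the only skeletal ring built and the last one closed, is formed (step 7).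

Key step: step 7

Remark: the target is read from its SMILES as the 9-O-(4-hydroxybenzoate) of (7R,8S,8'S)-lariciresinol (2,3-trans-3,4-cis oxolane). In the SMILES of titanium species the cyclopentadienyl ligands are drawn as σ-bonded C5H5 groups.

## Route

Step 1
Reactants: 1 4-(benzyloxy)-3-methoxybenzaldehyde; 2 vinylmagnesium bromide
Product: 3 rac-1-[4-(benzyloxy)-3-methoxyphenyl]prop-2-en-1-ol
Conditions: 2 (1.2 equiv), THF, 0 °C; then sat. aq. NH4Cl
Reagents that add atoms: none
Why: 1,2-addition of a vinyl Grignard reagent to an aromatic aldehyde; the carbinol centre (future C7) is formed racemic on purpose and is resolved in step 2, and the buffered quench avoids acid-induced allylic transposition.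

Step 2
Reactants: 3 rac-1-[4-(benzyloxy)-3-methoxyphenyl]prop-2-en-1-ol
Product: 4 (S)-[4-(benzyloxy)-3-methoxyphenyl][(R)-oxiran-2-yl]methanol
Conditions: Ti(OiPr)4 (0.10 equiv), L-(+)-DIPT (0.12 equiv), anhydrous TBHP (0.45 equiv), 4 Å MS, CH2Cl2, −20 °C
Reagents that add atoms: tert-butyl hydroperoxide CC(C)(C)OO
Why: Sharpless kinetic resolution (catalytic asymmetric epoxidation of a secondary allylic alcohol): with L-(+)-DIPT the (R)-carbinol is the fast-reacting enantiomer and is epoxidised with erythro selectivity, so limiting TBHP should give the (1S,2R)-epoxy alcohol (same spatial arrangement at C7, descriptor changed only by priority) and leave the (S)-alcohol, which sets C7 by the catalyst while the oxirane CH centre is erased again in step 7.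

Step 3
Reactants: 1 4-(benzyloxy)-3-methoxybenzaldehyde; 5 ethyl (triphenylphosphoranylidene)acetate
Product: 6 ethyl (E)-3-[4-(benzyloxy)-3-methoxyphenyl]prop-2-enoate
Conditions: 5 (1.1 equiv), toluene, 80 °C
Reagents that add atoms: none
Why: Wittig olefination with a stabilised ylide, which gives the (E)-cinnamate from aromatic aldehydes under neutral conditions.

Step 4
Reactants: 6 ethyl (E)-3-[4-(benzyloxy)-3-methoxyphenyl]prop-2-enoate
Product: 7 (E)-3-[4-(benzyloxy)-3-methoxyphenyl]prop-2-en-1-ol
Conditions: DIBAL-H (2.3 equiv), CH2Cl2, −78 → 0 °C; then aq. Rochelle salt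
Reagents that add atoms: none
Why: 1,2-reduction of an α,β-unsaturated ester with DIBAL-H gives the allylic alcohol without touching the alkene geometry or the benzyl ether.

Step 5
Reactants: 7 (E)-3-[4-(benzyloxy)-3-methoxyphenyl]prop-2-en-1-ol
Product: 8 (E)-1-(benzyloxy)-4-(3-bromoprop-1-en-1-yl)-2-methoxybenzene
Conditions: PBr3 (0.4 equiv), Et2O, 0 °C; used crude at once
Reagents that add atoms: phosphorus tribromide BrP(Br)Br
Why: bromination of a primary allylic alcohol with PBr3 (SN2 on the phosphite ester) at low temperature keeps the (E)-alkene, and the labile electron-rich bromide is not stored.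

Step 6
Reactants: 4 (S)-[4-(benzyloxy)-3-methoxyphenyl][(R)-oxiran-2-yl]methanol; 8 (E)-1-(benzyloxy)-4-(3-bromoprop-1-en-1-yl)-2-methoxybenzene
Product: 9 (R)-2-[(S)-[4-(benzyloxy)-3-methoxyphenyl]{[(E)-3-[4-(benzyloxy)-3-methoxyphenyl]prop-2-en-1-yl]oxy}methyl]oxirane
Conditions: NaH (1.1 equiv, added last), Bu4NI (cat.), THF–DMF, 0 °C → rt
Reagents that add atoms: none
Why: Williamson ether synthesis in which deprotonated 4 is trapped by the very reactive allylic bromide already present, faster than it can undergo Payne rearrangement, and no stereocentre is touched.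

Step 7
Reactants: 9 (R)-2-[(S)-[4-(benzyloxy)-3-methoxyphenyl]{[(E)-3-[4-(benzyloxy)-3-methoxyphenyl]prop-2-en-1-yl]oxy}methyl]oxirane
Product: 13 [(2R,3S,4S)-4-[4-(benzyloxy)-3-methoxybenzyl]-2-[4-(benzyloxy)-3-methoxyphenyl]oxolan-3-yl]methanol, via C8 titanoxy radical 10 (not isolated), via C7' benzylic radical 11 (not isolated), via bis-titanium(IV) species 12 (not isolated)
Conditions: Cp2TiCl2 (2.5 equiv), Zn dust, THF, rt (green Cp2TiCl), added slowly to 9 in THF (0.02 M), rt; then cold 1 M HCl, short contact
Reagents that add atoms: none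
Why: Cp2TiCl binds the oxirane oxygen and transfers one electron, so the C8–O bond breaks homolytically to the secondary C8 radical 10 with the titanoxy group on C9; 10 adds to C8' of the styrenyl double bond (C8–C8' bond, oxolane closed), the benzylic C7' radical 11 is captured by a second Cp2TiCl to give 12, and HCl protonates the C7'–Ti and C9–O–Ti bonds. The closest known reaction type is the titanocene(III)-mediated reductive epoxide opening/radical cyclisation (Nugent–RajanBabu reaction), which is established for epoxy ethers that carry a cinnamyl-type acceptor and tolerates aryl benzyl ethers. The only ring closed is the oxolane, by 5-exo-trig closure of a 3-oxa-5-hexenyl radical through a chair-like transition state. C8 is planar in 10, so the oxirane configuration is erased and C7 is the only source of stereochemical information: its aryl group sits pseudo-equatorial and the CH2OTi arm on C8 turns away from it (7,8-trans), while the styryl arm takes the pseudo-equatorial position, which places the new C8'–C7' bond cis to the C9 arm and trans to the aryl group (8,8'-cis, the usual 1,5-cis/2,5-trans preference of substituted hexenyl radicals). The step needs cleavage of C8–O rather than C9–O, secured by the terminal oxirane (secondary versus primary radical), and it needs cyclisation to outrun capture of 10 by Ti(III), which would end in β-elimination; this is secured by the conjugated styrene acceptor, the ether oxygen in the tether and slow addition at high dilution. Minor diastereomers should be removable by chromatography at this stage, and the only free hydroxyl group of 13 is the C9–OH that the ester needs.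

Step 8
Reactants: 13 [(2R,3S,4S)-4-[4-(benzyloxy)-3-methoxybenzyl]-2-[4-(benzyloxy)-3-methoxyphenyl]oxolan-3-yl]methanol; 14 4-(benzyloxy)benzoic acid
Product: 15 [(2R,3S,4S)-4-[4-(benzyloxy)-3-methoxybenzyl]-2-[4-(benzyloxy)-3-methoxyphenyl]oxolan-3-yl]methyl 4-(benzyloxy)benzoate
Conditions: DCC (1.2 equiv), DMAP (cat.), CH2Cl2, 0 °C → rt
Reagents that add atoms: none
Why: Steglich esterification of the only free hydroxyl group (C9–OH) under neutral conditions that do not ionise the benzylic C7–O bond and involve no stereocentre.

Step 9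
Reactants: 15 [(2R,3S,4S)-4-[4-(benzyloxy)-3-methoxybenzyl]-2-[4-(benzyloxy)-3-methoxyphenyl]oxolan-3-yl]methyl 4-(benzyloxy)benzoate
Product: 16 agastinol
Conditions: H2 (1 atm), 10% Pd/C, EtOAc–EtOH, rt; stopped after uptake of 3 equiv H2
Reagents that add atoms: none
Why: catalytic hydrogenolysis of aryl benzyl ethers, which under neutral conditions at 1 atm are cleaved much faster than the ring C7–O bond (a benzylic dialkyl ether), while the C9 ester is not benzylic at its alkyl carbon, so the oxolane, the ester and all three stereocentres should stay untouched.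

## Compound list

1 | 4-(benzyloxy)-3-methoxybenzaldehyde | COc1cc(C=O)ccc1OCc1ccccc1 | starting material
2 | vinylmagnesium bromide | C=C[Mg]Br | starting material
3 | rac-1-[4-(benzyloxy)-3-methoxyphenyl]prop-2-en-1-ol | COc1cc(C(O)C=C)ccc1OCc1ccccc1 | intermediate
4 | (S)-[4-(benzyloxy)-3-methoxyphenyl][(R)-oxiran-2-yl]methanol | O[C@@H](c1ccc(OCc2ccccc2)c(OC)c1)[C@H]1CO1 | intermediate
5 | ethyl (triphenylphosphoranylidene)acetate | CCOC(=O)C=P(c1ccccc1)(c1ccccc1)c1ccccc1 | starting material
6 | ethyl (E)-3-[4-(benzyloxy)-3-methoxyphenyl]prop-2-enoate | CCOC(=O)/C=C/c1ccc(OCc2ccccc2)c(OC)c1 | intermediate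
7 | (E)-3-[4-(benzyloxy)-3-methoxyphenyl]prop-2-en-1-ol | OC/C=C/c1ccc(OCc2ccccc2)c(OC)c1 | intermediate
8 | (E)-1-(benzyloxy)-4-(3-bromoprop-1-en-1-yl)-2-methoxybenzene | BrC/C=C/c1ccc(OCc2ccccc2)c(OC)c1 | intermediate
9 | epoxy cinnamyl ether, (S) at C7, (R) at the oxirane CH, (E)-alkene | COc1cc(/C=C/CO[C@@H](c2ccc(OCc3ccccc3)c(OC)c2)[C@H]2CO2)ccc1OCc1ccccc1 | intermediate
10 | C8 radical with Cp2(Cl)Ti–O on C9 (not isolated) | COc1cc(/C=C/CO[C@@H](c2ccc(OCc3ccccc3)c(OC)c2)[CH]CO[Ti](Cl)(C4C=CC=C4)C5C=CC=C5)ccc1OCc1ccccc1 | intermediate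
11 | cyclised C7' benzylic radical with Cp2(Cl)Ti–O on C9 (not isolated) | COc1cc([CH][C@@H]2CO[C@@H](c3ccc(OCc4ccccc4)c(OC)c3)[C@@H]2CO[Ti](Cl)(C4C=CC=C4)C5C=CC=C5)ccc1OCc1ccccc1 | intermediate
12 | C7'-titanium(IV) C9-titanoxy oxolane (not isolated) | COc1cc(C([Ti](Cl)(C4C=CC=C4)C5C=CC=C5)[C@@H]2CO[C@@H](c3ccc(OCc4ccccc4)c(OC)c3)[C@@H]2CO[Ti](Cl)(C4C=CC=C4)C5C=CC=C5)ccc1OCc1ccccc1 | intermediate
13 | (7R,8S,8'S)-4,4'-di-O-benzyllariciresinol | COc1cc(C[C@@H]2CO[C@@H](c3ccc(OCc4ccccc4)c(OC)c3)[C@@H]2CO)ccc1OCc1ccccc1 | intermediate
14 | 4-(benzyloxy)benzoic acid | O=C(O)c1ccc(OCc2ccccc2)cc1 | starting material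
15 | tri-O-benzylagastinol | COc1cc(C[C@@H]2CO[C@@H](c3ccc(OCc4ccccc4)c(OC)c3)[C@@H]2COC(=O)c2ccc(OCc3ccccc3)cc2)ccc1OCc1ccccc1 | intermediate
16 | agastinol, [(2R,3S,4S)-4-(4-hydroxy-3-methoxybenzyl)-2-(4-hydroxy-3-methoxyphenyl)oxolan-3-yl]methyl 4-hydroxybenzoate | COc1cc(C[C@@H]2CO[C@@H](c3ccc(O)c(OC)c3)[C@@H]2COC(=O)c2ccc(O)cc2)ccc1O | target

## Step count and risks

Total step count: 9.
Longest linear sequence: 7 steps (steps 3–9, from 1).

**Step 7.**
- What may go wrong: capture of the C8 radical by a second Ti(III) before ring closure, followed by β-elimination; dimerisation of the benzylic radical; or weak diastereofacial control.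
- Fallback: the same C8 radical is generated in a tin hydride chain, where no metal can trap it.
- It sets out from 9 (with 14). The oxirane is opened at its CH2 terminus by acid 14 (cat. Bu4NBr, MeCN, 80 °C) to give the (2R,3S)-hydroxy ester F1.
- The secondary C8–OH of F1 is converted with PhOC(S)Cl, pyridine and DMAP in CH2Cl2 into the phenyl thionocarbonate F2.
- Bu3SnH/AIBN (slow addition, toluene, 85 °C; Barton–McCombie-type radical generation followed by 5-exo cyclisation through the same chair-like transition state) should give the ester-bearing oxolane directly.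
- The fallback comes back to the route at 15 and replaces steps 7 and 8.

**Step 6.**
- What may go wrong: Payne rearrangement of the deprotonated epoxy alcohol, or ionisation and polymerisation of the electron-rich bromide before it is alkylated.
- Fallback: the SN2 reaction on a labile bromide is replaced by π-allylpalladium chemistry on a stable ester.
- It sets out from 7 (with 4). Acetylation (Ac2O, pyridine) gives the cinnamyl acetate F3.
- Palladium-catalysed allylic etherification with the zinc alkoxide of 4 (Et2Zn 0.5 equiv, Pd(OAc)2, a bulky biaryl phosphine, THF, rt) should attack the unsubstituted allyl terminus and give the linear (E)-ether. The non-vinylic oxirane is inert to Pd(0).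
- The fallback comes back at 9 and replaces steps 5 and 6.

**Step 2.**
- What may go wrong: too small a rate difference between the enantiomers, or Lewis-acid-induced ionisation or opening of the electron-rich benzylic epoxy alcohol. Either erodes the enantiomeric purity carried through the whole route.
- Fallback: resolution and epoxidation are separated.
- It sets out from 3. Immobilised Candida antarctica lipase B with vinyl acetate (MTBE, 30 °C) should acylate the (R)-enantiomer, following the empirical rule for secondary alcohols with aryl as the large group. This gives the (R)-allylic acetate F4, which is separated from the (S)-alcohol.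
- Methanolysis (K2CO3, MeOH, 0 °C) gives the (R)-allylic alcohol F5.
- A matched Sharpless epoxidation of F5 (L-(+)-DIPT, Ti(OiPr)4, TBHP 1.5 equiv, −20 °C) is no longer a resolution and gives the erythro epoxy alcohol.
- The fallback comes back at 4.

## Further compounds

F1 | step 7 | (2R,3S)-3-[4-(benzyloxy)-3-methoxyphenyl]-3-{[(E)-3-[4-(benzyloxy)-3-methoxyphenyl]prop-2-en-1-yl]oxy}-2-hydroxypropyl 4-(benzyloxy)benzoate | COc1cc(/C=C/CO[C@@H](c2ccc(OCc3ccccc3)c(OC)c2)[C@H](O)COC(=O)c2ccc(OCc3ccccc3)cc2)ccc1OCc1ccccc1
F2 | step 7 | O-phenyl thionocarbonate of F1 at the C8 hydroxyl group | COc1cc(/C=C/CO[C@@H](c2ccc(OCc3ccccc3)c(OC)c2)[C@H](OC(=S)Oc2ccccc2)COC(=O)c2ccc(OCc3ccccc3)cc2)ccc1OCc1ccccc1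
F3 | step 6 | (E)-3-[4-(benzyloxy)-3-methoxyphenyl]prop-2-en-1-yl acetate | CC(=O)OC/C=C/c1ccc(OCc2ccccc2)c(OC)c1
F4 | step 2 | (R)-1-[4-(benzyloxy)-3-methoxyphenyl]prop-2-en-1-yl acetate | CC(=O)O[C@@H](c1ccc(OCc2ccccc2)c(OC)c1)C=C
F5 | step 2 | (R)-1-[4-(benzyloxy)-3-methoxyphenyl]prop-2-en-1-ol | O[C@@H](c1ccc(OCc2ccccc2)c(OC)c1)C=C
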